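**Strategy.** The cyclopentenone ring C8–C9(=O)–C10(Cl)=C11–C12(OH) has exactly the oxidation pattern that a 2-furylcarbinol delivers on Piancatelli rearrangement. The ring is therefore disconnected at C8–C12, back to a 3-chloro-5-[(Z)-oct-2-enyl]furan joined through its C2 to the C8 carbinol of a D-xylose-derived C1–C8 chain. In one operation the key step dearomatises the furan, forms the C8–C12 bond by 4π electrocyclisation, closes the five-membered ring and creates the C12 tertiary carbinol and the C8 centre. Its precursor is the furylcarbinol (either C8 epimer) with C5/C6 as a trans-acetonide, C7 as a TBS ether and C1 as the methyl ester.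

Key step: step 16

Assumption: atoms carry the prostanoid numbers of the target (C1 ester carbon, C8 and C12 the ring carbons bearing the chains, C20 the methyl group); the furylcarbinol is used as the mixture of C8 epimers because both ionise to the same cation.

Remark on regiochemistry: a 3-halofuran is deprotonated next to the halogen (C2), so the octenyl group can be placed on C5 only while C2 is blocked; a trimethylsilyl group serves as the block and is removed in the same flask.

Step 1
Reactants: 1 D-xylose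
Product: 2 D-xylose diethyl dithioacetal
Conditions: EtSH, conc. HCl, 0 °C
Reagents that add atoms: ethanethiol, CCS
Why: Fischer dithioacetalisation traps the open-chain aldehyde form and leaves the three carbinol stereocentres (the later C5, C6 and C7) untouched.

Step 2
Reactants: 2 D-xylose diethyl dithioacetal
Product: 3 2,3:4,5-di-O-isopropylidene-D-xylose diethyl dithioacetal
Conditions: Me2C(OMe)2, TsOH·H2O (cat.), acetone, rt
Reagents that add atoms: 2,2-dimethoxypropane, COC(C)(C)OC
Why: Thermodynamic acetonide formation (transketalisation) should tie the threo O2/O3 pair into a trans-dioxolane and the terminal O4/O5 pair into a second dioxolane, the usual pattern for pentose dithioacetals.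

Step 3
Reactants: 3 2,3:4,5-di-O-isopropylidene-D-xylose diethyl dithioacetal
Product: 4 2,3:4,5-di-O-isopropylidene-aldehydo-D-xylose
Conditions: I2, NaHCO3, acetone–H2O, 0 °C → rt
Reagents that add atoms: water, O
Why: Iodine-promoted oxidative hydrolysis of the dithioacetal under bicarbonate buffering unmasks the aldehyde, and the acetonides and the α-stereocentre are expected to survive.

Step 4
Reactants: 4 2,3:4,5-di-O-isopropylidene-aldehydo-D-xylose
Product: 6 methyl (3Z,5S,6R,7R)-5,6:7,8-bis(isopropylidenedioxy)oct-3-enoate, via sodium carboxylate 5 (not isolated)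
Conditions: [Ph3PCH2CH2CO2H]Br, NaN(SiMe3)2 (2 equiv), THF, −78 °C → rt; then MeI, DMF, rt
Reagents that add atoms: (2-carboxyethyl)triphenylphosphonium bromide, OC(=O)CC[P+](c1ccccc1)(c1ccccc1)c1ccccc1.[Br-]; iodomethane, CI
Why: Wittig olefination with the non-stabilised carboxylate ylide adds C1–C3 in one bond-forming event and SN2 O-methylation of the carboxylate gives the ester, the alkene geometry being of no consequence because it is hydrogenated in step 5.

Step 5
Reactants: 6 methyl (3Z,5S,6R,7R)-5,6:7,8-bis(isopropylidenedioxy)oct-3-enoate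
Product: 7 methyl (5S,6R,7R)-5,6:7,8-bis(isopropylidenedioxy)octanoate
Conditions: H2 (1 atm), Pd/C, EtOAc, rt
Reagents that add atoms: none
Why: Heterogeneous catalytic hydrogenation in a neutral solvent should saturate the C3=C4 alkene faster than it cleaves the allylic C–O bond, and the acetonides and ester are inert.

Step 6
Reactants: 7 methyl (5S,6R,7R)-5,6:7,8-bis(isopropylidenedioxy)octanoate
Product: 8 methyl (5S,6S,7R)-7,8-dihydroxy-5,6-(isopropylidenedioxy)octanoate
Conditions: AcOH–H2O (7:3), rt
Reagents that add atoms: none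
Why: Acid-catalysed acetal hydrolysis is faster for a terminal dioxolane than for an internal trans-dioxolane, so only the C7/C8 diol should be unmasked, and no hydroxyl δ to the ester is freed, which rules out lactonisation.

Step 7
Reactants: 8 methyl (5S,6S,7R)-7,8-dihydroxy-5,6-(isopropylidenedioxy)octanoate
Product: 9 methyl (5S,6R,7R)-7,8-bis(tert-butyldimethylsilyloxy)-5,6-(isopropylidenedioxy)octanoate
Conditions: TBSOTf, 2,6-lutidine, CH2Cl2, 0 °C
Reagents that add atoms: tert-butyldimethylsilyl triflate, CC(C)(C)[Si](C)(C)OS(=O)(=O)C(F)(F)F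
Why: Silylation with the silyl triflate and a hindered base should protect both hydroxyls, including the hindered secondary one at C7.

Step 8
Reactants: 9 methyl (5S,6R,7R)-7,8-bis(tert-butyldimethylsilyloxy)-5,6-(isopropylidenedioxy)octanoate
Product: 10 methyl (5S,6R,7R)-7-(tert-butyldimethylsilyloxy)-8-hydroxy-5,6-(isopropylidenedioxy)octanoate
Conditions: HF·pyridine, pyridine, THF, 0 °C
Reagents that add atoms: none
Why: Selective desilylation with buffered HF·pyridine removes a primary silyl ether much faster than a secondary one and does not touch the acetonide.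

Step 9
Reactants: 10 methyl (5S,6R,7R)-7-(tert-butyldimethylsilyloxy)-8-hydroxy-5,6-(isopropylidenedioxy)octanoate
Product: 11 methyl (5S,6R,7S)-7-(tert-butyldimethylsilyloxy)-5,6-(isopropylidenedioxy)-8-oxooctanoate
Conditions: TEMPO (cat.), PhI(OAc)2, CH2Cl2, rt
Reagents that add atoms: none
Why: Oxoammonium (TEMPO) oxidation of the primary alcohol under non-basic conditions should give the α-silyloxy aldehyde without over-oxidation or epimerisation at C7.

Step 10
Reactants: 12 oct-2-yn-1-ol
Product: 13 (Z)-oct-2-en-1-ol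
Conditions: H2 (1 atm), Pd/CaCO3 poisoned with Pb(OAc)2, quinoline, hexane, rt
Reagents that add atoms: none
Why: Semihydrogenation over the lead-poisoned palladium catalyst delivers both hydrogens to one face of the alkyne and so sets the Z alkene of the C13–C20 chain.

Step 11
Reactants: 13 (Z)-oct-2-en-1-ol
Product: 14 (Z)-1-bromooct-2-ene
Conditions: CBr4, PPh3, CH2Cl2, 0 °C
Reagents that add atoms: carbon tetrabromide, BrC(Br)(Br)Br
Why: Appel bromination replaces the primary allylic hydroxyl by SN2 at low temperature, which should keep the Z geometry, and the bromide is used at once.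

Step 12
Reactants: 15 3-bromofuran
Product: 17 3-bromo-2-(trimethylsilyl)furan, via 3-bromo-2-lithiofuran 16 (not isolated)
Conditions: LiN(iPr)2, THF, −78 °C; Me3SiCl
Reagents that add atoms: chlorotrimethylsilane, C[Si](C)(C)Cl
Why: Directed deprotonation removes the C2–H flanked by the ring oxygen and the bromine, and C-silylation blocks this most acidic position.

Step 13
Reactants: 17 3-bromo-2-(trimethylsilyl)furan
Product: 19 3-chloro-2-(trimethylsilyl)furan, via 3-lithio-2-(trimethylsilyl)furan 18 (not isolated)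
Conditions: nBuLi, Et2O, −78 °C; C2Cl6, −78 °C → rt
Reagents that add atoms: hexachloroethane, ClC(Cl)(Cl)C(Cl)(Cl)Cl
Why: Bromine–lithium exchange at −78 °C followed by electrophilic chlorination swaps bromine for the chlorine of the target, which is inert to the later organolithium steps.

Step 14
Reactants: 19 3-chloro-2-(trimethylsilyl)furan; 14 (Z)-1-bromooct-2-ene
Product: 22 3-chloro-5-[(Z)-oct-2-en-1-yl]furan, via 5-lithiofuran 20 (not isolated), via silylated octenylfuran 21 (not isolated)
Conditions: nBuLi, THF, −78 → 0 °C; 14, −78 °C → rt; then Bu4NF, THF, rt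
Reagents that add atoms: none
Why: With C2 blocked, α-lithiation can occur only at C5, SN2 alkylation of the furyllithium with the primary allylic bromide keeps the Z alkene, and fluoride-induced protodesilylation frees C2.

Step 15
Reactants: 22 3-chloro-5-[(Z)-oct-2-en-1-yl]furan; 11 methyl (5S,6R,7S)-7-(tert-butyldimethylsilyloxy)-5,6-(isopropylidenedioxy)-8-oxooctanoate
Product: 24 methyl (5S,6R,7R,8RS)-7-(tert-butyldimethylsilyloxy)-8-{3-chloro-5-[(Z)-oct-2-en-1-yl]furan-2-yl}-8-hydroxy-5,6-(isopropylidenedioxy)octanoate (both C8 epimers), via 2-furyllithium 23 (not isolated)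
Conditions: LiN(iPr)2, THF, −78 °C; 11, −78 °C; AcOH quench at −78 °C
Reagents that add atoms: none
Why: Deprotonation at C2 between oxygen and chlorine gives the furyllithium, whose 1,2-addition to the aldehyde at −78 °C is far faster than attack on the methyl ester, and no selectivity at C8 is needed because both epimers feed the same cation in step 16.

Step 16
Reactants: 24 methyl (5S,6R,7R,8RS)-7-(tert-butyldimethylsilyloxy)-8-{3-chloro-5-[(Z)-oct-2-en-1-yl]furan-2-yl}-8-hydroxy-5,6-(isopropylidenedioxy)octanoate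
Product: 26 methyl (5S,6R,7R,8R,12S,14Z)-7-(tert-butyldimethylsilyloxy)-10-chloro-12-hydroxy-5,6-(isopropylidenedioxy)-9-oxoprosta-10,14-dien-1-oate, via C8-epimeric cyclopentenone 25 (not isolated)
Conditions: Dy(OTf)3 (10 mol %), tBuOH–H2O (5:1), 80 °C; crude product, then Et3N (cat.), CH2Cl2, rt
Reagents that add atoms: water, O
Why: Dy(OTf)3 ionises either C8 epimer to the same furfuryl cation, water adds at the octenyl-bearing furan carbon (C12), the hemiketal opens to a 1-hydroxypentadienyl cation spanning C8–C12, and loss of a proton after ring closure leaves the C9 ketone and the C10(Cl)=C11 alkene. This is the Piancatelli rearrangement as established for 5-alkyl-2-furylcarbinols under lanthanide triflate or ZnCl2 catalysis, applied here to a furan that carries chlorine at C10. The five-membered ring closes by thermal conrotatory 4π electrocyclisation that forms C8–C12. C12 is fixed by the sense of conrotation, for which the only bias is C7: with C7–H in the plane of the cation to avoid allylic strain against the C9 oxygen, bonding on the face anti to the dioxolane carbon C6 (hydroxyl outside on the C12 terminus, as in known closures) leads to the target series, a preference that is plausible but not secure. C8 is first set with its chain trans to the C12 hydroxyl by the conrotation and is then epimerised through the enol by Et3N to the more stable arrangement with the two carbon chains trans, C8 being the only enolisable ring position. The step needs water attack at C12 instead of C8 (attack at C8 merely returns the carbinol), a single sense of rotation, and intact acetonide, silyl ether, ester and Z alkene, which the nearly neutral aqueous medium should tolerate.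

Step 17
Reactants: 26 methyl (5S,6R,7R,8R,12S,14Z)-7-(tert-butyldimethylsilyloxy)-10-chloro-12-hydroxy-5,6-(isopropylidenedioxy)-9-oxoprosta-10,14-dien-1-oate
Product: 27 methyl (5S,6R,7R,8R,12S,14Z)-10-chloro-5,6,7,12-tetrahydroxy-9-oxoprosta-10,14-dien-1-oate
Conditions: Dowex 50W-X8 (H+ form), MeOH, rt; resin filtered off before concentration
Reagents that add atoms: none
Why: Acid-catalysed methanolysis exchanges the acetonide and cleaves the silyl ether in one operation, and methanol as solvent holds C1 as the methyl ester by mass action so that the free C5 hydroxyl should not close a δ-lactone.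

Step 18
Reactants: 27 methyl (5S,6R,7R,8R,12S,14Z)-10-chloro-5,6,7,12-tetrahydroxy-9-oxoprosta-10,14-dien-1-oate
Product: 28 punaglandin 2, methyl (5S,6R,7R,8R,12S,14Z)-5,6,7-triacetoxy-10-chloro-12-hydroxy-9-oxoprosta-10,14-dien-1-oate
Conditions: Ac2O, pyridine, CH2Cl2, 0 °C
Reagents that add atoms: acetic anhydride, CC(=O)OC(C)=O
Why: Pyridine-mediated acetylation esterifies the three secondary hydroxyls, the hindered tertiary C12 hydroxyl should stay free without a nucleophilic catalyst, and the low temperature limits β-elimination of the C7 acetate.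

**Compound list**

1 | D-xylose | O=C[C@H](O)[C@@H](O)[C@H](O)CO | starting material
2 | D-xylose diethyl dithioacetal | CCSC(SCC)[C@H](O)[C@@H](O)[C@H](O)CO | intermediate
3 | 2,3:4,5-di-O-isopropylidene-D-xylose diethyl dithioacetal | CCSC(SCC)[C@@H]1OC(C)(C)O[C@H]1[C@H]1COC(C)(C)O1 | intermediate
4 | 2,3:4,5-di-O-isopropylidene-aldehydo-D-xylose | O=C[C@@H]1OC(C)(C)O[C@H]1[C@H]1COC(C)(C)O1 | intermediate
5 | sodium (3Z,5S,6R,7R)-5,6:7,8-bis(isopropylidenedioxy)oct-3-enoate | [Na+].[O-]C(=O)C/C=C\[C@@H]1OC(C)(C)O[C@H]1[C@H]1COC(C)(C)O1 | intermediate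
6 | methyl (3Z,5S,6R,7R)-5,6:7,8-bis(isopropylidenedioxy)oct-3-enoate | COC(=O)C/C=C\[C@@H]1OC(C)(C)O[C@H]1[C@H]1COC(C)(C)O1 | intermediate
7 | methyl (5S,6R,7R)-5,6:7,8-bis(isopropylidenedioxy)octanoate | COC(=O)CCC[C@@H]1OC(C)(C)O[C@H]1[C@H]1COC(C)(C)O1 | intermediate
8 | methyl (5S,6S,7R)-7,8-dihydroxy-5,6-(isopropylidenedioxy)octanoate | COC(=O)CCC[C@@H]1OC(C)(C)O[C@H]1[C@H](O)CO | intermediate
9 | methyl (5S,6R,7R)-7,8-bis(tert-butyldimethylsilyloxy)-5,6-(isopropylidenedioxy)octanoate | COC(=O)CCC[C@@H]1OC(C)(C)O[C@H]1[C@H](O[Si](C)(C)C(C)(C)C)CO[Si](C)(C)C(C)(C)C | intermediate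
10 | methyl (5S,6R,7R)-7-(tert-butyldimethylsilyloxy)-8-hydroxy-5,6-(isopropylidenedioxy)octanoate | COC(=O)CCC[C@@H]1OC(C)(C)O[C@H]1[C@H](O[Si](C)(C)C(C)(C)C)CO | intermediate
11 | methyl (5S,6R,7S)-7-(tert-butyldimethylsilyloxy)-5,6-(isopropylidenedioxy)-8-oxooctanoate | COC(=O)CCC[C@@H]1OC(C)(C)O[C@H]1[C@H](O[Si](C)(C)C(C)(C)C)C=O | intermediate
12 | oct-2-yn-1-ol | CCCCCC#CCO | starting material
13 | (Z)-oct-2-en-1-ol | CCCCC/C=C\CO | intermediate
14 | (Z)-1-bromooct-2-ene | CCCCC/C=C\CBr | intermediate
15 | 3-bromofuran | Brc1ccoc1 | starting material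
16 | 3-bromo-2-lithiofuran | [Li]c1occc1Br | intermediate
17 | 3-bromo-2-(trimethylsilyl)furan | C[Si](C)(C)c1occc1Br | intermediate
18 | 3-lithio-2-(trimethylsilyl)furan | [Li]c1ccoc1[Si](C)(C)C | intermediate
19 | 3-chloro-2-(trimethylsilyl)furan | C[Si](C)(C)c1occc1Cl | intermediate
20 | 3-chloro-5-lithio-2-(trimethylsilyl)furan | [Li]c1cc(Cl)c(o1)[Si](C)(C)C | intermediate
21 | 3-chloro-5-[(Z)-oct-2-en-1-yl]-2-(trimethylsilyl)furan | CCCCC/C=C\Cc1cc(Cl)c(o1)[Si](C)(C)C | intermediate
22 | 3-chloro-5-[(Z)-oct-2-en-1-yl]furan | CCCCC/C=C\Cc1cc(Cl)co1 | intermediate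
23 | 3-chloro-2-lithio-5-[(Z)-oct-2-en-1-yl]furan | CCCCC/C=C\Cc1cc(Cl)c([Li])o1 | intermediate
24 | methyl (5S,6R,7R,8RS)-7-(tert-butyldimethylsilyloxy)-8-{3-chloro-5-[(Z)-oct-2-en-1-yl]furan-2-yl}-8-hydroxy-5,6-(isopropylidenedioxy)octanoate (C8 epimer mixture) | CCCCC/C=C\Cc1cc(Cl)c(o1)C(O)[C@@H](O[Si](C)(C)C(C)(C)C)[C@@H]2OC(C)(C)O[C@H]2CCCC(=O)OC | intermediate
25 | methyl (5S,6R,7R,8S,12S,14Z)-7-(tert-butyldimethylsilyloxy)-10-chloro-12-hydroxy-5,6-(isopropylidenedioxy)-9-oxoprosta-10,14-dien-1-oate (C8 epimer of 26) | CCCCC/C=C\C[C@@]1(O)C=C(Cl)C(=O)[C@H]1[C@@H](O[Si](C)(C)C(C)(C)C)[C@@H]2OC(C)(C)O[C@H]2CCCC(=O)OC | intermediate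
26 | methyl (5S,6R,7R,8R,12S,14Z)-7-(tert-butyldimethylsilyloxy)-10-chloro-12-hydroxy-5,6-(isopropylidenedioxy)-9-oxoprosta-10,14-dien-1-oate | CCCCC/C=C\C[C@@]1(O)C=C(Cl)C(=O)[C@@H]1[C@@H](O[Si](C)(C)C(C)(C)C)[C@@H]2OC(C)(C)O[C@H]2CCCC(=O)OC | intermediate
27 | methyl (5S,6R,7R,8R,12S,14Z)-10-chloro-5,6,7,12-tetrahydroxy-9-oxoprosta-10,14-dien-1-oate | CCCCC/C=C\C[C@@]1(O)C=C(Cl)C(=O)[C@@H]1[C@@H](O)[C@H](O)[C@H](CCCC(=O)OC)O | intermediate
28 | punaglandin 2, methyl (5S,6R,7R,8R,12S,14Z)-5,6,7-triacetoxy-10-chloro-12-hydroxy-9-oxoprosta-10,14-dien-1-oate | CCCCC/C=C\C[C@@]1(O)C=C(Cl)C(=O)[C@@H]1[C@@H](OC(C)=O)[C@H](OC(C)=O)[C@H](CCCC(=O)OC)OC(C)=O | target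

**Step count.** Total: 18 steps. Longest linear sequence: 13 steps (steps 1–9 and 15–18, from D-xylose).

**Steps most likely to fail**

Step 16. Ionisation of the carbinol may be slow, because the chlorine on the furan and the C7 oxygen both destabilise the furfuryl cation. Hydrolysis of the acetonide or silyl ether, a 1,2-hydride shift from C7, or conrotation in both senses could then compete with the rearrangement. The fallback sets out from 14 and 11, returns to the route at 26, and introduces the chlorine after the ring is formed. Furan is lithiated (nBuLi, THF, 0 °C) to 2-furyllithium F1 and alkylated with 14 to 2-[(Z)-oct-2-en-1-yl]furan F2. Renewed lithiation at the free α-position gives 5-lithio-2-[(Z)-oct-2-en-1-yl]furan F3, which adds to 11 at −78 °C to give the chlorine-free furylcarbinol F4. Under the conditions of step 16 this electron-richer 5-alkyl-2-furylcarbinol should rearrange through the chlorine-free C8-epimeric cyclopentenone F5 to the equilibrated chlorine-free hydroxycyclopentenone F6. Nucleophilic epoxidation of the enone (H2O2, K2CO3, MeOH, 0 °C) gives the 10,11-epoxy ketone F7. HCl in Et2O–CH2Cl2 at 0 °C opens the epoxide at C10 to the 10-chloro-11-hydroxy ketone F8, which loses water to give 26. Facial selectivity of the closure would still rest on C7.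

Step 17. The liberated C7 β-hydroxy ketone may dehydrate across C7–C8 under the acid needed for the acetonide, or acetal exchange may stay incomplete. The fallback sets out from 26, returns at 28, and unmasks the oxygens one after the other so that the β-hydroxy ketone never meets a strong acid. Pyridinium p-toluenesulfonate in MeOH at rt exchanges only the acetonide and gives the 5,6-diol 7-silyl ether F9. Ac2O and pyridine give the 5,6-diacetate 7-silyl ether F10. Buffered HF·pyridine in THF at 0 °C frees C7 to give the 5,6-diacetate 7-alcohol F11. Ac2O and pyridine at 0 °C then give 28.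

Step 4. The carboxyethyl ylide may fragment by loss of Ph3P, and the basic medium may epimerise the α-alkoxy aldehyde before olefination takes place. The fallback sets out from 4, returns at 7, and builds C1–C3 by metathesis. Methylenetriphenylphosphorane F12 (from Ph3PCH3Br and NaN(SiMe3)2, THF, 0 °C) converts 4 into 1,2-dideoxy-3,4:5,6-di-O-isopropylidene-D-xylo-hex-1-enitol F13. Cross-metathesis with methyl but-3-enoate (second-generation Hoveyda–Grubbs catalyst, CH2Cl2, 40 °C) gives methyl (3E,5S,6R,7R)-5,6:7,8-bis(isopropylidenedioxy)oct-3-enoate F14, which is hydrogenated as in step 5 to 7.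

**Further compounds**

F1 | step 16 | 2-furyllithium | [Li]c1ccco1
F2 | step 16 | 2-[(Z)-oct-2-en-1-yl]furan | CCCCC/C=C\Cc1ccco1
F3 | step 16 | 5-lithio-2-[(Z)-oct-2-en-1-yl]furan | CCCCC/C=C\Cc1ccc([Li])o1
F4 | step 16 | chlorine-free furylcarbinol (C8 epimer mixture) | CCCCC/C=C\Cc1ccc(o1)C(O)[C@@H](O[Si](C)(C)C(C)(C)C)[C@@H]2OC(C)(C)O[C@H]2CCCC(=O)OC
F5 | step 16 | chlorine-free C8-epimeric cyclopentenone | CCCCC/C=C\C[C@@]1(O)C=CC(=O)[C@H]1[C@@H](O[Si](C)(C)C(C)(C)C)[C@@H]2OC(C)(C)O[C@H]2CCCC(=O)OC
F6 | step 16 | chlorine-free hydroxycyclopentenone (configuration as in 26) | CCCCC/C=C\C[C@@]1(O)C=CC(=O)[C@@H]1[C@@H](O[Si](C)(C)C(C)(C)C)[C@@H]2OC(C)(C)O[C@H]2CCCC(=O)OC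
F7 | step 16 | 10,11-epoxy ketone (either epoxide face) | CCCCC/C=C\C[C@@]1(O)C2OC2C(=O)[C@@H]1[C@@H](O[Si](C)(C)C(C)(C)C)[C@@H]3OC(C)(C)O[C@H]3CCCC(=O)OC
F8 | step 16 | 10-chloro-11-hydroxy ketone | CCCCC/C=C\C[C@@]1(O)C(O)C(Cl)C(=O)[C@@H]1[C@@H](O[Si](C)(C)C(C)(C)C)[C@@H]2OC(C)(C)O[C@H]2CCCC(=O)OC
F9 | step 17 | 5,6-diol 7-silyl ether | CCCCC/C=C\C[C@@]1(O)C=C(Cl)C(=O)[C@@H]1[C@@H](O[Si](C)(C)C(C)(C)C)[C@H](O)[C@H](CCCC(=O)OC)O
F10 | step 17 | 5,6-diacetate 7-silyl ether | CCCCC/C=C\C[C@@]1(O)C=C(Cl)C(=O)[C@@H]1[C@@H](O[Si](C)(C)C(C)(C)C)[C@H](OC(C)=O)[C@H](CCCC(=O)OC)OC(C)=O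
F11 | step 17 | 5,6-diacetate 7-alcohol | CCCCC/C=C\C[C@@]1(O)C=C(Cl)C(=O)[C@@H]1[C@@H](O)[C@H](OC(C)=O)[C@H](CCCC(=O)OC)OC(C)=O
F12 | step 4 | methylenetriphenylphosphorane | C=P(c1ccccc1)(c1ccccc1)c1ccccc1
F13 | step 4 | 1,2-dideoxy-3,4:5,6-di-O-isopropylidene-D-xylo-hex-1-enitol | C=C[C@@H]1OC(C)(C)O[C@H]1[C@H]1COC(C)(C)O1
F14 | step 4 | methyl (3E,5S,6R,7R)-5,6:7,8-bis(isopropylidenedioxy)oct-3-enoate | COC(=O)C/C=C/[C@@H]1OC(C)(C)O[C@H]1[C@H]1COC(C)(C)O1
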